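**Plan**
1. Numbering: benzofuran O1, C2 (bears ring C), C3, C3a, C4 to C7, C7a. Ring A is C3a/C4/C5/C6/C7/C7a and ring B is the furan. The target has no stereocentre.
2. Enabling feature: ring A has C5-OH beside C6-OMe and C7-prenyl, and C4-H is its only free position. C5 can therefore be a ketene carbonyl carbon, C4 the ketene CH, C6 the CH of a methyl enol ether, C7 its prenylated carbon, and C7a=C3a the 2,3-bond of a furan.
3. Cuts, in retrosynthetic order: ring C O-allyl; C5–C6 (six-electron closure) together with C3a–C4 (Wolff shift); C4–C5 (acylation of diazomethane); C6–C7 (formylation); O1–C2/C7a (Paal–Knorr); C3–C3a (phenacyl alkylation); C7–CH2 of the prenyl group (dianion alkylation).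
4. Forward order: ring C is bought as 3,5-dihydroxyacetophenone and its two phenols are differentiated. Ring B closes in step 6 and ring A closes last, on the finished furan, before deallylation.
5. Stereochemistry: nothing has to be set. The stereocentres that arise on the way are racemic and transient, and the enol ether geometry disappears when C6 becomes aromatic.

Key step: step 11

Assumption: the enol ether compounds are drawn as the E isomer (OMe trans to the furan). Any Z isomer would be carried along, because both geometries lead to the same phenol.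

**Step 1**
Reactants: 1 3,5-dihydroxyacetophenone
Product: 2 1-(3-hydroxy-5-methoxyphenyl)ethanone
Conditions: MeI (1.0 equiv), K2CO3 (1.0 equiv), acetone, reflux
Reagents that add atoms: iodomethane CI
Why: Williamson etherification of a diphenol with two equivalent OH groups and one equivalent of MeI should give the monoether statistically, with diol (recycled) and diether removed by chromatography.

**Step 2**
Reactants: 2 1-(3-hydroxy-5-methoxyphenyl)ethanone
Product: 3 1-[3-(allyloxy)-5-methoxyphenyl]ethanone
Conditions: allyl bromide, K2CO3, acetone, reflux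
Reagents that add atoms: allyl bromide C=CCBr
Why: Williamson allylation of the remaining phenol installs a group that tolerates the amide bases, catalytic acid, silanolate and long-wave light used later and that leaves under neutral palladium catalysis without touching the prenyl group.

**Step 3**
Reactants: 3 1-[3-(allyloxy)-5-methoxyphenyl]ethanone
Product: 5 2-bromo-1-[3-(allyloxy)-5-methoxyphenyl]ethanone, via trimethylsilyl enol ether 4 (not isolated)
Conditions: LiN(SiMe3)2, THF, −78 °C; Me3SiCl, −78 to 0 °C; then NBS, THF, −78 to 0 °C
Reagents that add atoms: N-bromosuccinimide O=C1CCC(=O)N1Br; chlorotrimethylsilane C[Si](C)(C)Cl (its silyl group is present in 4 only)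
Why: Electrophilic bromination of a silyl enol ether is used because this alkene is far more nucleophilic than the allyl double bond or the dialkoxyarene, so bromine should enter only at the α-carbon.

**Step 4**
Reactants: 6 ethyl acetoacetate; 7 prenyl bromide (1-bromo-3-methylbut-2-ene)
Product: 8 ethyl 7-methyl-3-oxooct-6-enoate
Conditions: NaH, THF, 0 °C; n-BuLi, 0 °C; then 7, 0 °C to rt; aq HCl quench
Reagents that add atoms: none
Why: In the γ-alkylation of the acetoacetate dianion the more basic terminal carbanion reacts first, by SN2 at the primary carbon of the allylic bromide, and this makes the bond between the future C7 and the prenyl CH2.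

**Step 5**
Reactants: 8 ethyl 7-methyl-3-oxooct-6-enoate; 5 2-bromo-1-[3-(allyloxy)-5-methoxyphenyl]ethanone
Product: 9 ethyl 2-{2-[3-(allyloxy)-5-methoxyphenyl]-2-oxoethyl}-7-methyl-3-oxooct-6-enoate (racemic)
Conditions: NaH, THF, 0 °C; then 5, 0 °C to rt
Reagents that add atoms: none
Why: Acetoacetic ester C-alkylation of the preformed sodium enolate with a very reactive phenacyl bromide should outrun the Feist–Benary aldol path and form C3–C3a, and the new stereocentre is racemic and is lost in step 6.

**Step 6**
Reactants: 9 ethyl 2-{2-[3-(allyloxy)-5-methoxyphenyl]-2-oxoethyl}-7-methyl-3-oxooct-6-enoate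
Product: 10 ethyl 5-[3-(allyloxy)-5-methoxyphenyl]-2-(4-methylpent-3-en-1-yl)furan-3-carboxylate
Conditions: p-TsOH·H2O (5 mol %), toluene, Dean–Stark, reflux
Reagents that add atoms: none
Why: Paal–Knorr cyclodehydration of the 1,4-diketone closes ring B with aryl at C5, ester at C3 and the side chain at C2 of the furan, under the same catalytic acid conditions that trisubstituted alkenes survive in routine ketalisations.

**Step 7**
Reactants: 10 ethyl 5-[3-(allyloxy)-5-methoxyphenyl]-2-(4-methylpent-3-en-1-yl)furan-3-carboxylate
Product: 11 ethyl 5-[3-(allyloxy)-5-methoxyphenyl]-2-(5-methyl-1-oxohex-4-en-2-yl)furan-3-carboxylate (racemic, in equilibrium with its enol)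
Conditions: LiN(iPr)2 (2.2 equiv), THF, −78 °C; HCO2Et, −78 to −20 °C; AcOH quench
Reagents that add atoms: ethyl formate CCOC=O
Why: Lateral deprotonation of a 2-alkyl-3-furoate gives an extended dienolate that can react only at the side-chain carbon (furan C5 is blocked), and the crossed Claisen formylation is driven by the second equivalent of base, which turns the product into its conjugated enolate.

**Step 8**
Reactants: 11 ethyl 5-[3-(allyloxy)-5-methoxyphenyl]-2-(5-methyl-1-oxohex-4-en-2-yl)furan-3-carboxylate
Product: 12 ethyl 5-[3-(allyloxy)-5-methoxyphenyl]-2-[(1E)-1-methoxy-5-methylhexa-1,4-dien-2-yl]furan-3-carboxylate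
Conditions: Me2SO4, K2CO3, DMF, 0 °C to rt
Reagents that add atoms: dimethyl sulfate COS(=O)(=O)OC
Why: O-alkylation of a stabilised potassium enolate by a hard electrophile in a dipolar aprotic solvent follows the standard conversion of α-aryl-β-hydroxyacrylates into β-methoxyacrylates, whereas C-methylation would have to build a quaternary carbon and give up conjugation with the furoate.

**Step 9**
Reactants: 12 ethyl 5-[3-(allyloxy)-5-methoxyphenyl]-2-[(1E)-1-methoxy-5-methylhexa-1,4-dien-2-yl]furan-3-carboxylate
Product: 13 potassium 5-[3-(allyloxy)-5-methoxyphenyl]-2-[(1E)-1-methoxy-5-methylhexa-1,4-dien-2-yl]furan-3-carboxylate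
Conditions: KOSiMe3 (1.5 equiv), THF, rt to 40 °C; evaporate, triturate with pentane
Reagents that add atoms: potassium trimethylsilanolate C[Si](C)(C)[O-].[K+]
Why: Anhydrous ester cleavage with silanolate delivers the carboxylate salt directly, so the enol ether never meets aqueous acid or a neighbouring free carboxylic acid that could add to it and form a lactone.

**Step 10**
Reactants: 13 potassium 5-[3-(allyloxy)-5-methoxyphenyl]-2-[(1E)-1-methoxy-5-methylhexa-1,4-dien-2-yl]furan-3-carboxylate
Product: 15 2-diazo-1-{5-[3-(allyloxy)-5-methoxyphenyl]-2-[(1E)-1-methoxy-5-methylhexa-1,4-dien-2-yl]furan-3-yl}ethanone, via isobutyl mixed carbonic anhydride 14 (not isolated)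
Conditions: i-BuOCOCl, THF, −15 °C; then CH2N2 (excess), Et2O, 0 °C to rt, dark; used promptly
Reagents that add atoms: diazomethane C=[N+]=[N-]; isobutyl chloroformate CC(C)COC(=O)Cl (its atoms are present in 14 only)
Why: Acylation of diazomethane by a mixed carbonic anhydride, the first stage of the Arndt–Eistert sequence, forms C4–C5 without any HCl, so the enol ether and the alkenes, which diazomethane does not attack, should remain intact.

**Step 11**
Reactants: 15 2-diazo-1-{5-[3-(allyloxy)-5-methoxyphenyl]-2-[(1E)-1-methoxy-5-methylhexa-1,4-dien-2-yl]furan-3-yl}ethanone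
Product: 18 ring C O-allyl dinklagein A (2-[3-(allyloxy)-5-methoxyphenyl]-6-methoxy-7-(3-methylbut-2-en-1-yl)benzofuran-5-ol), via furan-3-ylketene 16 (not isolated), via benzofuran-5(6H)-one 17 (not isolated)
Conditions: hν (365 nm LED), dry degassed toluene (0.005 M), 20 °C; then 80 °C
Reagents that add atoms: none
Why: Light of a wavelength that the diazoketone absorbs but the 2-arylbenzofuran product does not expels N2 while the electron-rich furan-3-yl group shifts from the carbonyl carbon to the diazo carbon (Wolff rearrangement, new bond C3a–C4), giving ketene 16 in which the former ester carbon is C5 and the former diazomethane carbon is C4. In 16 the ketene C4=C5, the furan C3a=C7a and the enol ether C7=C6 make up a dienylketene whose central double bond is held cis by ring B, and ring A closes by a thermal disrotatory six-electron electrocyclisation that joins C5 to C6 and gives dienone 17. C6 of 17 is the only new stereocentre, it forms racemic with nothing to control it, and it is erased when its hydrogen moves to the C5 oxygen, a shift paid for by the aromaticity of rings A and B, which is also why both enol ether geometries end in 18. The closest known reaction type is the final stage of the Danheiser benzannulation with aryl and heteroaryl diazoketones, in which a photochemical Wolff rearrangement feeds a dienylketene that contains an aromatic double bond and closes to a fused phenol. The step needs the concerted shift to win over carbene addition to the enol ether, prenyl and allyl alkenes, and this is favoured by the s-Z conformation of a diazoketone with hydrogen on the diazo carbon, by direct metal-free excitation and by the good migratory aptitude of the furyl group. It also needs six-membered closure to win over ketene–enol ether [2+2] addition and over capture of 16 by water, by 18 or by itself, which is secured by the cis-locked triene (the [2+2] adduct would be a strained furan-fused bicyclo[2.1.1]hexenone), by high dilution in dry degassed solvent and by the final warming.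

**Step 12**
Reactants: 18 ring C O-allyl dinklagein A
Product: 19 dinklagein A (2-(3-hydroxy-5-methoxyphenyl)-6-methoxy-7-(3-methylbut-2-en-1-yl)benzofuran-5-ol)
Conditions: Pd(PPh3)4 (5 mol %), morpholine (10 equiv), THF, rt
Reagents that add atoms: none
Why: In this Tsuji–Trost deallylation zerovalent palladium ionises the allyl aryl ether to a π-allyl complex and the phenoxide, excess morpholine takes up the allyl group before the free C5 phenol can, and the C-bound prenyl group has no leaving group and stays inert.

**Compound list**
1 | 3,5-dihydroxyacetophenone | CC(=O)c1cc(O)cc(O)c1 | starting material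
2 | 1-(3-hydroxy-5-methoxyphenyl)ethanone | CC(=O)c1cc(O)cc(OC)c1 | intermediate
3 | 1-[3-(allyloxy)-5-methoxyphenyl]ethanone | CC(=O)c1cc(OC)cc(OCC=C)c1 | intermediate
4 | {1-[3-(allyloxy)-5-methoxyphenyl]ethenyloxy}trimethylsilane | C=C(O[Si](C)(C)C)c1cc(OC)cc(OCC=C)c1 | intermediate
5 | 2-bromo-1-[3-(allyloxy)-5-methoxyphenyl]ethanone | O=C(CBr)c1cc(OC)cc(OCC=C)c1 | intermediate
6 | ethyl acetoacetate | CCOC(=O)CC(C)=O | starting material
7 | prenyl bromide | CC(C)=CCBr | starting material
8 | ethyl 7-methyl-3-oxooct-6-enoate | CCOC(=O)CC(=O)CCC=C(C)C | intermediate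
9 | ethyl 2-{2-[3-(allyloxy)-5-methoxyphenyl]-2-oxoethyl}-7-methyl-3-oxooct-6-enoate (racemic) | CCOC(=O)C(CC(=O)c1cc(OC)cc(OCC=C)c1)C(=O)CCC=C(C)C | intermediate
10 | ethyl 5-[3-(allyloxy)-5-methoxyphenyl]-2-(4-methylpent-3-en-1-yl)furan-3-carboxylate | CCOC(=O)c1cc(-c2cc(OC)cc(OCC=C)c2)oc1CCC=C(C)C | intermediate
11 | ethyl 5-[3-(allyloxy)-5-methoxyphenyl]-2-(5-methyl-1-oxohex-4-en-2-yl)furan-3-carboxylate (racemic) | CCOC(=O)c1cc(-c2cc(OC)cc(OCC=C)c2)oc1C(C=O)CC=C(C)C | intermediate
12 | ethyl 5-[3-(allyloxy)-5-methoxyphenyl]-2-[(1E)-1-methoxy-5-methylhexa-1,4-dien-2-yl]furan-3-carboxylate | CCOC(=O)c1cc(-c2cc(OC)cc(OCC=C)c2)oc1/C(CC=C(C)C)=C/OC | intermediate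
13 | potassium 5-[3-(allyloxy)-5-methoxyphenyl]-2-[(1E)-1-methoxy-5-methylhexa-1,4-dien-2-yl]furan-3-carboxylate | [K+].[O-]C(=O)c1cc(-c2cc(OC)cc(OCC=C)c2)oc1/C(CC=C(C)C)=C/OC | intermediate
14 | isobutyl mixed carbonic anhydride of the furan-3-carboxylic acid | CC(C)COC(=O)OC(=O)c1cc(-c2cc(OC)cc(OCC=C)c2)oc1/C(CC=C(C)C)=C/OC | intermediate
15 | 2-diazo-1-{5-[3-(allyloxy)-5-methoxyphenyl]-2-[(1E)-1-methoxy-5-methylhexa-1,4-dien-2-yl]furan-3-yl}ethanone | [N-]=[N+]=CC(=O)c1cc(-c2cc(OC)cc(OCC=C)c2)oc1/C(CC=C(C)C)=C/OC | intermediate
16 | 2-{5-[3-(allyloxy)-5-methoxyphenyl]-2-[(1E)-1-methoxy-5-methylhexa-1,4-dien-2-yl]furan-3-yl}ethenone | O=C=Cc1cc(-c2cc(OC)cc(OCC=C)c2)oc1/C(CC=C(C)C)=C/OC | intermediate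
17 | 2-[3-(allyloxy)-5-methoxyphenyl]-6-methoxy-7-(3-methylbut-2-en-1-yl)benzofuran-5(6H)-one (racemic) | COC1C(=O)C=C2C=C(c3cc(OC)cc(OCC=C)c3)OC2=C1CC=C(C)C | intermediate
18 | ring C O-allyl dinklagein A | C=CCOc1cc(OC)cc(-c2cc3cc(O)c(OC)c(CC=C(C)C)c3o2)c1 | intermediate
19 | dinklagein A | COc1cc(O)cc(-c2cc3cc(O)c(OC)c(CC=C(C)C)c3o2)c1 | target

**Step count**
Total: 12 steps. Longest linear sequence: 11 steps (steps 1 to 3 and 5 to 12, from 3,5-dihydroxyacetophenone). Step 4 is a one-step side branch.

**Steps most likely to fail**

**Step 11.**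
- Risk: part of the excited diazoketone may leak into carbene addition to the nearby enol ether. The ketene may also be taken up by the phenol as it forms, by moisture or by itself before ring A closes.
- Fallback: it sets out from 15 and returns at 18, and it reaches the same ketene thermally from the homologous acid. Compound 15 is rearranged in the dark with silver benzoate and Et3N in aqueous THF (Arndt–Eistert homologation). Water traps the ketene at once and, after a buffered work-up, gives {5-[3-(allyloxy)-5-methoxyphenyl]-2-[(1E)-1-methoxy-5-methylhexa-1,4-dien-2-yl]furan-3-yl}acetic acid F1.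
- Heating this acid in Ac2O with NaOAc forms the mixed anhydride, which eliminates to the furylketene at a temperature where the C5–C6 closure is immediate. The phenol is acetylated as it appears and cannot intercept ketene, so the product is ring C O-allyl dinklagein A 5-acetate F2. K2CO3 in MeOH removes the acetate and gives 18.

**Step 7.**
- Risk: deprotonation at the secondary side-chain carbon may be incomplete. The dienolate may condense with the ester of a second molecule, and the new enolate oxygen may attack the neighbouring ester.
- Fallback: it sets out from 10 and returns at 13, and it replaces the ester by a carboxylate that cannot act as an acylating agent. Saponification of 10 with LiOH gives 5-[3-(allyloxy)-5-methoxyphenyl]-2-(4-methylpent-3-en-1-yl)furan-3-carboxylic acid F3. Excess LiN(iPr)2 converts it into the carboxylate/lateral carbanion dianion, a known species for 2-alkyl-3-furoic acids.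
- A DMF quench and buffered work-up give 5-[3-(allyloxy)-5-methoxyphenyl]-2-(5-methyl-1-oxohex-4-en-2-yl)furan-3-carboxylic acid F4, which may rest as its lactol. Me2SO4 and K2CO3 in DMF methylate both the carboxylate and the enolate oxygen to give methyl 5-[3-(allyloxy)-5-methoxyphenyl]-2-[(1E)-1-methoxy-5-methylhexa-1,4-dien-2-yl]furan-3-carboxylate F5. KOSiMe3 cleaves this ester to 13.

**Step 8.**
- Risk: methylation may occur at carbon instead of oxygen, or the enolate oxygen may cyclise onto the ester faster than it is methylated.
- Fallback: it sets out from 11 and returns at 12, and it avoids a free enolate oxygen altogether. Trimethyl orthoformate with catalytic pyridinium tosylate in MeOH converts 11 into ethyl 5-[3-(allyloxy)-5-methoxyphenyl]-2-(1,1-dimethoxy-5-methylhex-4-en-2-yl)furan-3-carboxylate F6.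
- KN(SiMe3)2 in THF then removes the lateral proton, which is vinylogous to the ester, and methoxide leaves by an E1cB elimination to give 12. This is the way β,β-dimethoxy esters are turned into β-methoxyacrylates.

**Further compounds**
F1 | step 11 | {5-[3-(allyloxy)-5-methoxyphenyl]-2-[(1E)-1-methoxy-5-methylhexa-1,4-dien-2-yl]furan-3-yl}acetic acid | OC(=O)Cc1cc(-c2cc(OC)cc(OCC=C)c2)oc1/C(CC=C(C)C)=C/OC
F2 | step 11 | ring C O-allyl dinklagein A 5-acetate | CC(=O)Oc1cc2cc(-c3cc(OC)cc(OCC=C)c3)oc2c(CC=C(C)C)c1OC
F3 | step 7 | 5-[3-(allyloxy)-5-methoxyphenyl]-2-(4-methylpent-3-en-1-yl)furan-3-carboxylic acid | OC(=O)c1cc(-c2cc(OC)cc(OCC=C)c2)oc1CCC=C(C)C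
F4 | step 7 | 5-[3-(allyloxy)-5-methoxyphenyl]-2-(5-methyl-1-oxohex-4-en-2-yl)furan-3-carboxylic acid (racemic) | OC(=O)c1cc(-c2cc(OC)cc(OCC=C)c2)oc1C(C=O)CC=C(C)C
F5 | step 7 | methyl 5-[3-(allyloxy)-5-methoxyphenyl]-2-[(1E)-1-methoxy-5-methylhexa-1,4-dien-2-yl]furan-3-carboxylate | COC(=O)c1cc(-c2cc(OC)cc(OCC=C)c2)oc1/C(CC=C(C)C)=C/OC
F6 | step 8 | ethyl 5-[3-(allyloxy)-5-methoxyphenyl]-2-(1,1-dimethoxy-5-methylhex-4-en-2-yl)furan-3-carboxylate (racemic) | CCOC(=O)c1cc(-c2cc(OC)cc(OCC=C)c2)oc1C(CC=C(C)C)C(OC)OC
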